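**Retrosynthetic overview**
- Target (30) ⇐ acetate-directed gold-catalysed hydration of the C5≡C6 alkyne in cyclodecyne lactone 29 (C6 ketone made last).
- 29 ⇐ reagent-controlled reduction of the C1 ketone of ten-membered cycloalkynone 27, then lactonisation (γ-lactone formed after the carbocycle).
- 27 ⇐ ring expansion of six-membered ring A in vinylogous acyl triflate 24: intramolecular Barbier allylation makes C1–C10, Grob fragmentation cleaves C1–C6 and gives the alkyne.
- 24 ⇐ ring A iodide 11 (from cyclohexenone by asymmetric conjugate methylation) + aldol 15 (2-methoxypropene + acrolein) + angelic acid + 2-(bromomethyl)acrylic acid.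
- Ring order: ring A (six-membered, purchased) → ten-membered carbocycle → γ-lactone.

Assumption: locants follow the target as C13H2=C11–C12(=O)–O–C1H–C2H2–C3H(Me)–C4H(OMe)–C5H2–C6(=O)–C7(Me)(OAc)–C8H2–C9H(OAng)–C10H(–C1, –C11), target = (1R,3R,4R,7R,9S,10S); donors of one or two atoms (Me2Zn, MeI, MeOH, Ac2O, Tf2O, water, silyl reagents) are treated as reagents, not starting materials.

**Step 1**
Reactants: 1 cyclohex-2-en-1-one
Product: 3 (R)-trimethyl[(3-methylcyclohex-1-en-1-yl)oxy]silane, via zinc enolate 2 (not isolated)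
Conditions: Me2Zn, Cu(OTf)2 (1 mol %), (R,S,S)-Feringa phosphoramidite (2 mol %), toluene, −30 °C; then Me3SiOTf, −30 → 0 °C
Reagents that add atoms: dimethylzinc, C[Zn]C; trimethylsilyl triflate, C[Si](C)(C)OS(=O)(=O)C(F)(F)F
Why: Copper-catalysed asymmetric conjugate addition (Feringa type) sets C3 (R) under ligand control (the ligand enantiomer that gives the 3R adduct is used), and silylation fixes the enol ether regiospecifically on the C4 side.

**Step 2**
Reactants: 3 (R)-trimethyl[(3-methylcyclohex-1-en-1-yl)oxy]silane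
Product: 5 (2S,3R)-2-hydroxy-3-methylcyclohexan-1-one, via lithium enolate 4 (not isolated)
Conditions: MeLi, THF, 0 °C; then 3-phenyl-2-(phenylsulfonyl)oxaziridine, −78 °C; NH4Cl (aq)
Reagents that add atoms: 3-phenyl-2-(phenylsulfonyl)oxaziridine, O=S(=O)(c1ccccc1)N1OC1c1ccccc1
Why: Davis enolate hydroxylation; the oxidant attacks the enolate face opposite the adjacent C3 methyl group, giving the trans ketol (C4 set).

**Step 3**
Reactants: 5 (2S,3R)-2-hydroxy-3-methylcyclohexan-1-one
Product: 6 (2S,3R)-2-methoxy-3-methylcyclohexan-1-one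
Conditions: MeI, Ag2O, 4 Å sieves, Et2O, 35 °C
Reagents that add atoms: iodomethane, CI
Why: Purdie O-methylation under non-basic conditions, so the α-stereocentre is not epimerised.

**Step 4**
Reactants: 6 (2S,3R)-2-methoxy-3-methylcyclohexan-1-one
Product: 8 (5R,6S)-6-methoxy-5-methylcyclohex-2-en-1-one, via silyl enol ether 7 (not isolated)
Conditions: LiN(iPr)2, Me3SiCl, THF, −78 °C; then Pd(OAc)2 (10 mol %), O2, DMSO, 25 °C
Reagents that add atoms: none
Why: Saegusa–Ito dehydrogenation; kinetic deprotonation occurs at the CH2 remote from the methoxy-bearing carbon, so the alkene is C6=C1 and C3/C4 are untouched.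

**Step 5**
Reactants: 8 (5R,6S)-6-methoxy-5-methylcyclohex-2-en-1-one
Product: 10 (5R,6S)-3,6-dimethoxy-5-methylcyclohex-2-en-1-one, via selenide 9 (not isolated)
Conditions: PhSeCl, MeOH, CH2Cl2, 0 °C; then H2O2, pyridine, 0 → 25 °C
Reagents that add atoms: methanol, CO
Why: Methoxyselenenylation of the enone (MeOH at the β-carbon C1) followed by selenoxide syn-elimination gives the vinylogous ester with its carbonyl at C5.

**Step 6**
Reactants: 10 (5R,6S)-3,6-dimethoxy-5-methylcyclohex-2-en-1-one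
Product: 11 (5R,6S)-2-iodo-3,6-dimethoxy-5-methylcyclohex-2-en-1-one
Conditions: I2, pyridine, CH2Cl2, 0 → 25 °C
Reagents that add atoms: iodine, II
Why: Electrophilic α-iodination at the nucleophilic C6 of the vinylogous ester.

**Step 7**
Reactants: 12 2-methoxypropene; 13 acrolein
Product: 15 (R)-4-hydroxyhex-5-en-2-one, via enol ether adduct 14 (not isolated)
Conditions: Ti(OiPr)4 (5 mol %), binaphthyl Schiff-base ligand, 3,5-di-tert-butylsalicylic acid, 2,6-di-tert-butyl-4-methylpyridine, 0 °C; then HCl (2 M), Et2O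
Reagents that add atoms: water, O
Why: Carreira-type catalytic asymmetric aldol addition of an acetone equivalent; the ligand enantiomer that gives the R carbinol is used (this centre, C9, is inverted in step 9), and hydrolysis unmasks the methyl ketone.

**Step 8**
Reactants: 11 (5R,6S)-2-iodo-3,6-dimethoxy-5-methylcyclohex-2-en-1-one; 15 (R)-4-hydroxyhex-5-en-2-one
Product: 18 (5R,6S)-2-[(2R,4R)-2,4-dihydroxyhex-5-en-2-yl]-3,6-dimethoxy-5-methylcyclohex-2-en-1-one, via alkenylmagnesium chloride 16 (not isolated), via magnesium alkoxide 17 (not isolated)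
Conditions: 11, iPrMgCl·LiCl, THF, −40 °C; separately 15, tBuMgCl, THF, −78 °C; combine, −78 → −20 °C; NH4Cl (aq)
Reagents that add atoms: none
Why: Knochel iodine–magnesium exchange, then chelation-controlled Grignard addition to the methyl ketone; in the six-membered magnesium chelate the alkenyl group enters axially, giving the 1,3-anti diol and so the target configuration at C7 (R).

**Step 9**
Reactants: 18 (5R,6S)-2-[(2R,4R)-2,4-dihydroxyhex-5-en-2-yl]-3,6-dimethoxy-5-methylcyclohex-2-en-1-one; 19 angelic acid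
Product: 20 (3S,5R)-5-[(4R,5S)-2,5-dimethoxy-4-methyl-6-oxocyclohex-1-en-1-yl]-5-hydroxyhex-1-en-3-yl (Z)-2-methylbut-2-enoate
Conditions: PPh3, diisopropyl azodicarboxylate, THF, 0 °C
Reagents that add atoms: none
Why: Mitsunobu esterification of the secondary allylic alcohol with inversion makes C9 (S), turns the anti diol into the required syn C7/C9 pattern and installs the angelate without base; the tertiary alcohol does not react.

**Step 10**
Reactants: 20 (3S,5R)-5-[(4R,5S)-2,5-dimethoxy-4-methyl-6-oxocyclohex-1-en-1-yl]-5-hydroxyhex-1-en-3-yl (Z)-2-methylbut-2-enoate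
Product: 21 (3S,5R)-5-acetoxy-5-[(4R,5S)-2,5-dimethoxy-4-methyl-6-oxocyclohex-1-en-1-yl]hex-1-en-3-yl (Z)-2-methylbut-2-enoate
Conditions: Ac2O, Et3N, 4-(dimethylamino)pyridine (0.2 equiv), CH2Cl2, 25 °C
Reagents that add atoms: acetic anhydride, CC(=O)OC(C)=O
Why: Steglich-type nucleophile-catalysed acetylation of the tertiary alcohol; no stereocentre is touched.

**Step 11**
Reactants: 21 (3S,5R)-5-acetoxy-5-[(4R,5S)-2,5-dimethoxy-4-methyl-6-oxocyclohex-1-en-1-yl]hex-1-en-3-yl (Z)-2-methylbut-2-enoate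
Product: 22 (3S,5R)-5-acetoxy-5-[(3S,4R)-3-methoxy-4-methyl-6-oxo-2-(trifluoromethylsulfonyloxy)cyclohex-1-en-1-yl]hex-1-en-3-yl (Z)-2-methylbut-2-enoate
Conditions: Tf2O (1.1 equiv), 2,6-di-tert-butylpyridine (0.2 equiv), CH2Cl2, −78 → 0 °C
Reagents that add atoms: triflic anhydride, O=S(=O)(OS(=O)(=O)C(F)(F)F)C(F)(F)F
Why: Proposed new method: O-triflation of the vinylogous-ester carbonyl (C5=O) gives a 1-methoxy-3-triflyloxy allyl cation whose O-methyl group is removed by triflate in an SN2 step (MeOTf leaves), which unmasks the C1 ketone and leaves the triflate on C5 (net 1,3-transposition, no free dione that could eliminate the C7 acetate); the closest known reactions are the conversion of vinylogous esters into β-halo enones with oxalyl halides and the triflation of 1,3-diones to vinylogous acyl triflates.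

**Step 12**
Reactants: 22 (3S,5R)-5-acetoxy-5-[(3S,4R)-3-methoxy-4-methyl-6-oxo-2-(trifluoromethylsulfonyloxy)cyclohex-1-en-1-yl]hex-1-en-3-yl (Z)-2-methylbut-2-enoate; 23 2-(bromomethyl)acrylic acid
Product: 24 (2Z,4S,6R)-6-acetoxy-2-(bromomethyl)-6-[(3S,4R)-3-methoxy-4-methyl-6-oxo-2-(trifluoromethylsulfonyloxy)cyclohex-1-en-1-yl]-4-{[(Z)-2-methylbut-2-enoyl]oxy}hept-2-enoic acid
Conditions: second-generation Hoveyda–Grubbs catalyst (5 mol %), CH2Cl2, 40 °C
Reagents that add atoms: none
Why: Olefin cross-metathesis of the terminal alkene with the 1,1-disubstituted acrylic acid gives the trisubstituted allylic bromide (acid trans to C9); its geometry is lost on metalation.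

**Step 13**
Reactants: 24 (2Z,4S,6R)-6-acetoxy-2-(bromomethyl)-6-[(3S,4R)-3-methoxy-4-methyl-6-oxo-2-(trifluoromethylsulfonyloxy)cyclohex-1-en-1-yl]-4-{[(Z)-2-methylbut-2-enoyl]oxy}hept-2-enoic acid
Product: 27 ten-membered cycloalkynone methyl ester (C1 ketone, C5≡C6, C10 bearing 1-(methoxycarbonyl)vinyl; C3, C4, C7, C9, C10 arranged as in the target), via hydroxy acid 25 (not isolated), via potassium carboxylate 26 (not isolated)
Conditions: Zn dust, THF/NH4Cl (aq), 0 °C; neutral work-up; KN(SiMe3)2 (2.05 equiv), THF, −78 → 0 °C; then MeI, 0 → 25 °C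
Reagents that add atoms: iodomethane, CI
Why: Proposed new method: the allylzinc from the 2-(bromomethyl)acrylic acid unit adds through its γ-carbon (C10) to the C1 ketone in a chair-like six-membered transition state with the C9 and C10 substituents equatorial (C10 set trans to C9–O); the potassium alkoxide then undergoes Grob fragmentation (C1–C6 anti-periplanar to C5–OTf) to the ten-membered C1 ketone with the C5≡C6 alkyne, the carboxylate cannot lactonise and is methylated in the same flask; the closest known chemistry is addition/C–C cleavage of vinylogous acyl triflates with external organometallic or enolate nucleophiles and Barbier allylation of ketones with 2-(bromomethyl)acrylates.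

**Step 14**
Reactants: 27 ten-membered cycloalkynone methyl ester
Product: 29 alkyne lactone (target skeleton with C5≡C6 in place of C5H2–C6=O; all six stereocentres as in the target), via hydroxy ester 28 (not isolated)
Conditions: (S)-Me-CBS oxazaborolidine (0.3 equiv), catecholborane, toluene, −78 °C; then pyridinium p-toluenesulfonate, CH2Cl2, 25 °C
Reagents that add atoms: none
Why: Corey–Bakshi–Shibata reduction with the α-branched C10 side as the large group gives the (1R) alcohol, which lactonises onto C12 to the trans-fused α-methylene-γ-butyrolactone.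

**Step 15**
Reactants: 29 alkyne lactone
Product: 30 target
Conditions: Ph3PAuNTf2 (5 mol %), H2O (3 equiv), 1,4-dioxane, 25 °C
Reagents that add atoms: water, O
Why: Gold-catalysed alkyne hydration with neighbouring-group participation: the C7 acetate carbonyl attacks the activated alkyne 5-exo at C6, and hydrolysis of the dioxolanylium returns the acetate to C7, placing the ketone at C6 and CH2 at C5; no stereocentre is affected.

**Compound list**
1 | cyclohex-2-en-1-one | O=C1C=CCCC1 | starting material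
2 | methylzinc (R)-3-methylcyclohex-1-en-1-olate | C[C@H]1C=C(O[Zn]C)CCC1 | intermediate
3 | (R)-trimethyl[(3-methylcyclohex-1-en-1-yl)oxy]silane | C[C@H]1C=C(O[Si](C)(C)C)CCC1 | intermediate
4 | lithium (R)-3-methylcyclohex-1-en-1-olate | C[C@H]1C=C(O[Li])CCC1 | intermediate
5 | (2S,3R)-2-hydroxy-3-methylcyclohexan-1-one | C[C@@H]1CCCC(=O)[C@H]1O | intermediate
6 | (2S,3R)-2-methoxy-3-methylcyclohexan-1-one | C[C@@H]1CCCC(=O)[C@H]1OC | intermediate
7 | {[(5R,6S)-6-methoxy-5-methylcyclohex-1-en-1-yl]oxy}trimethylsilane | C[C@@H]1CCC=C(O[Si](C)(C)C)[C@H]1OC | intermediate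
8 | (5R,6S)-6-methoxy-5-methylcyclohex-2-en-1-one | C[C@@H]1CC=CC(=O)[C@H]1OC | intermediate
9 | (5R,6S)-3,6-dimethoxy-5-methyl-2-(phenylselanyl)cyclohexan-1-one (C2/C3 anti adduct, transient centres not defined) | C[C@@H]1CC(OC)C([Se]c2ccccc2)C(=O)[C@H]1OC | intermediate
10 | (5R,6S)-3,6-dimethoxy-5-methylcyclohex-2-en-1-one | C[C@@H]1CC(OC)=CC(=O)[C@H]1OC | intermediate
11 | (5R,6S)-2-iodo-3,6-dimethoxy-5-methylcyclohex-2-en-1-one | C[C@@H]1CC(OC)=C(I)C(=O)[C@H]1OC | intermediate
12 | 2-methoxypropene | COC(C)=C | starting material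
13 | acrolein | C=CC=O | starting material
14 | (R)-5-methoxyhexa-1,5-dien-3-ol | C=C(OC)C[C@@H](O)C=C | intermediate
15 | (R)-4-hydroxyhex-5-en-2-one | CC(=O)C[C@@H](O)C=C | intermediate
16 | [(4R,5S)-2,5-dimethoxy-4-methyl-6-oxocyclohex-1-en-1-yl]magnesium chloride | C[C@@H]1CC(OC)=C([Mg]Cl)C(=O)[C@H]1OC | intermediate
17 | chloromagnesium alkoxide of (R)-4-hydroxyhex-5-en-2-one | CC(=O)C[C@@H](O[Mg]Cl)C=C | intermediate
18 | (5R,6S)-2-[(2R,4R)-2,4-dihydroxyhex-5-en-2-yl]-3,6-dimethoxy-5-methylcyclohex-2-en-1-one | C=C[C@H](O)C[C@@](C)(O)C1=C(OC)C[C@@H](C)[C@H](OC)C1=O | intermediate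
19 | angelic acid, (Z)-2-methylbut-2-enoic acid | C/C=C(/C)C(=O)O | starting material
20 | (3S,5R)-5-[(4R,5S)-2,5-dimethoxy-4-methyl-6-oxocyclohex-1-en-1-yl]-5-hydroxyhex-1-en-3-yl (Z)-2-methylbut-2-enoate | C=C[C@@H](OC(=O)/C(C)=C\C)C[C@@](C)(O)C1=C(OC)C[C@@H](C)[C@H](OC)C1=O | intermediate
21 | (3S,5R)-5-acetoxy-5-[(4R,5S)-2,5-dimethoxy-4-methyl-6-oxocyclohex-1-en-1-yl]hex-1-en-3-yl (Z)-2-methylbut-2-enoate | C=C[C@@H](OC(=O)/C(C)=C\C)C[C@@](C)(OC(C)=O)C1=C(OC)C[C@@H](C)[C@H](OC)C1=O | intermediate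
22 | (3S,5R)-5-acetoxy-5-[(3S,4R)-3-methoxy-4-methyl-6-oxo-2-(trifluoromethylsulfonyloxy)cyclohex-1-en-1-yl]hex-1-en-3-yl (Z)-2-methylbut-2-enoate | C=C[C@@H](OC(=O)/C(C)=C\C)C[C@@](C)(OC(C)=O)C1=C(OS(=O)(=O)C(F)(F)F)[C@@H](OC)[C@H](C)CC1=O | intermediate
23 | 2-(bromomethyl)acrylic acid | C=C(CBr)C(=O)O | starting material
24 | (2Z,4S,6R)-6-acetoxy-2-(bromomethyl)-6-[(3S,4R)-3-methoxy-4-methyl-6-oxo-2-(trifluoromethylsulfonyloxy)cyclohex-1-en-1-yl]-4-{[(Z)-2-methylbut-2-enoyl]oxy}hept-2-enoic acid | OC(=O)/C(CBr)=C/[C@@H](OC(=O)/C(C)=C\C)C[C@@](C)(OC(C)=O)C1=C(OS(=O)(=O)C(F)(F)F)[C@@H](OC)[C@H](C)CC1=O | intermediate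
25 | Barbier adduct: bicyclo[4.4.0]dec-5-ene with tertiary C1–OH at the ring fusion, C5 enol triflate, C10 bearing 1-carboxyvinyl trans to C9–OAng (C1 configuration not defined, it is destroyed next) | C=C(C(=O)O)[C@@H]1[C@@H](OC(=O)/C(C)=C\C)C[C@@](C)(OC(C)=O)C2=C(OS(=O)(=O)C(F)(F)F)[C@@H](OC)[C@H](C)CC12O | intermediate
26 | potassium salt of the ring-expanded keto acid (C1 ketone, C5≡C6) | C=C(C(=O)[O-])[C@H]1C(=O)C[C@@H](C)[C@H](OC)C#C[C@](C)(OC(C)=O)C[C@@H]1OC(=O)/C(C)=C\C.[K+] | intermediate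
27 | ten-membered cycloalkynone methyl ester (C1 ketone, C5≡C6, stereocentres C3, C4, C7, C9, C10 as in the target) | C=C(C(=O)OC)[C@H]1C(=O)C[C@@H](C)[C@H](OC)C#C[C@](C)(OC(C)=O)C[C@@H]1OC(=O)/C(C)=C\C | intermediate
28 | (1R)-hydroxy ester from reduction of 27 | C=C(C(=O)OC)[C@H]1[C@H](O)C[C@@H](C)[C@H](OC)C#C[C@](C)(OC(C)=O)C[C@@H]1OC(=O)/C(C)=C\C | intermediate
29 | alkyne lactone (C5≡C6 analogue of the target, trans-fused α-methylene lactone) | C=C1C(=O)O[C@@H]2C[C@@H](C)[C@H](OC)C#C[C@](C)(OC(C)=O)C[C@H](OC(=O)/C(C)=C\C)[C@@H]12 | intermediate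
30 | target | C=C1C(=O)O[C@@H]2C[C@@H](C)[C@H](OC)CC(=O)[C@](C)(OC(C)=O)C[C@H](OC(=O)/C(C)=C\C)[C@@H]12 | target

**Totals**
Total steps: 15. Longest linear sequence: 14 steps (steps 1–6 and 8–15).

**Three steps most likely to fail**

Step 11 (new dealkylative triflation; the neighbouring tertiary acetate or incomplete demethylation could interfere). Fallback from 21 back to 22 by known chemistry: hydrolyse the methyl enol ether with dilute HCl in THF to the 1,3-dione F1 (drawn as its C5 enol), then triflate with Tf2O and pyridine at −78 °C, the standard preparation of vinylogous acyl triflates from 1,3-diones. The C5 enol, hydrogen-bonded to the C4 methoxy group and leaving the unhindered C1 as the ketone, is the tautomer expected to be trapped.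

Step 13 (new ring expansion; the alkoxide may not fragment cleanly, or C10 may epimerise). Fallback from 25 back to 27 by an Eschenmoser–Tanabe sequence: isolate 25 after the zinc step and esterify with Me3SiCHN2 to the methyl ester F2. Reduce the enol triflate with Pd(OAc)2/PPh3 and HCO2H/Bu3N to the tertiary allylic alcohol F3. Transpose by Babler–Dauben oxidation with pyridinium chlorochromate, C5H5NH[CrO3Cl], to the ring-fusion enone F4. Epoxidise with dimethyldioxirane to the epoxy ketone F5, and fragment with p-toluenesulfonylhydrazide in AcOH/CH2Cl2 to give 27.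

Step 15 (regiochemistry; a competing 1,3-acyloxy shift would give an enone). Fallback from 29 back to 30: N-iodosuccinimide in wet MeCN, by iodonium-induced 5-exo participation of the acetate (electrophile-induced cyclisation of an alkyne with a neighbouring ester), gives the α-iodo ketone F6 with iodine on C5. Zinc dust in NH4Cl-buffered aqueous THF then removes the iodine to give 30.

**Further compounds**
F1 | step 11 | (3S,5R)-5-acetoxy-5-[(3S,4R)-2-hydroxy-3-methoxy-4-methyl-6-oxocyclohex-1-en-1-yl]hex-1-en-3-yl (Z)-2-methylbut-2-enoate (C5 enol of the 1,3-dione) | C=C[C@@H](OC(=O)/C(C)=C\C)C[C@@](C)(OC(C)=O)C1=C(O)[C@@H](OC)[C@H](C)CC1=O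
F2 | step 13 | methyl ester of Barbier adduct 25 | C=C(C(=O)OC)[C@@H]1[C@@H](OC(=O)/C(C)=C\C)C[C@@](C)(OC(C)=O)C2=C(OS(=O)(=O)C(F)(F)F)[C@@H](OC)[C@H](C)CC12O
F3 | step 13 | tertiary allylic alcohol (C5–H in place of C5–OTf) | C=C(C(=O)OC)[C@@H]1[C@@H](OC(=O)/C(C)=C\C)C[C@@](C)(OC(C)=O)C2=C[C@@H](OC)[C@H](C)CC12O
F4 | step 13 | ring-fusion enone (C5 ketone, C6=C1) | C=C(C(=O)OC)[C@@H]1[C@@H](OC(=O)/C(C)=C\C)C[C@@](C)(OC(C)=O)C2=C1C[C@@H](C)[C@H](OC)C2=O
F5 | step 13 | α,β-epoxy ketone (C6–C1 epoxide, face not defined) | C=C(C(=O)OC)[C@@H]1[C@@H](OC(=O)/C(C)=C\C)C[C@@](C)(OC(C)=O)C23OC12C[C@@H](C)[C@H](OC)C3=O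
F6 | step 15 | 5-iodo derivative of the target (C5 configuration not defined) | C=C1C(=O)O[C@@H]2C[C@@H](C)[C@H](OC)C(I)C(=O)[C@](C)(OC(C)=O)C[C@H](OC(=O)/C(C)=C\C)[C@@H]12
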